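All runs come from a simulation on assumed constants; the scatter is artificial.

| setting | Sunday's | dawn | winter | noon | dusk | summer |
|---|---|---|---|---|---|---|
| starting material | 0.11 M | 0.060 M | 0.10 M | 0.10 M | 0.10 M | 0.10 M |
| partner | 0.050 M | 0.0500 M | 0.0500 M | 0.0500 M | 0.150 M | 0.0300 M |
| free catalyst | 0.57 mM | 0.57 mM | 0.20 mM | 0.57 mM | 0.57 mM | 0.80 mM |
| impurity | 0.23 mM | 0.23 mM | 0.23 mM | 0.23 mM | 0.060 mM | 0.23 mM |
| temperature | 0 °C | 0 °C | 30 °C | 0 °C | 40 °C | 20 °C |
| remark | run made earlier |  |  |  |  |  |
| time |  | 20 h | 20 h | 20 h | 20 h | 20 h |

Sunday's run (percent of the starting material charged)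

| time / h | product / % | starting material / % |
|---|---|---|
| 1.00 | 1.7 | 98.0 |
| 1.33 | 3.6 | 97.7 |
| 2.00 | 2.4 | 96.3 |
| 3.00 | 5.7 | 94.5 |
| 5.00 | 8.6 | 92.1 |
| 8.00 | 13.0 | 86.6 |
| 12.0 | 18.9 | 80.3 |

(readings scatter by 0.5 percentage points)

- the earlier runs do not show what temperature does; that part of a forecast is a guess
- no earlier run changes the charge of free catalyst; that part of a forecast is a guess
- no earlier run changes the charge of impurity; that part of a forecast is a guess

- the flasks by amount of product, in percent of the starting material charged, highest first, at 20 h (dawn / winter / noon / dusk / summer)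
- the same order at 6.0 d (dawn / winter / noon / dusk / summer)
- the amount of product, in percent of the starting material charged of the flask you put first, at 20 h
- the amount of product, in percent of the starting material charged of the flask you put last, at 20 h

- Millimoles per litre were the unit of my ledger: free catalyst and impurity are both charged in them, and I opened the account for winter, the flask with the smallest charge of free catalyst.
- The first entry came from Sunday's run. Its last reading, at 12.0 h, showed 18.9 % of product, which is 20.8 mM against 0.57 mM of free catalyst charged, or about 36.5 product per catalyst charged, so catalyst in that flask came back and worked again while 0.23 mM of impurity had been charged with it.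
- The second entry was my own guess, as no earlier run changes the impurity: each impurity takes one free catalyst out for good, and that catalyst does not come back.
- The third entry was winter's charge: 0.20 mM of free catalyst against 0.23 mM of impurity, so there was less catalyst than impurity.
- Winter came to −0.0300 mM: this working catalyst, the charge of free catalyst minus the charge of impurity, was the quantity I carried, and a negative value means that the impurity outnumbers the catalyst.
- I closed the books on that guess: winter's 0.20 mM of free catalyst was booked to the impurity, and 0.0300 mM of impurity stayed over, which is 13.0 % of its charge.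
- So I put winter last at 20 h and at 6.0 d, with its product standing still between the two times.
- The other flasks stayed positive, from 0.340 mM in noon and dawn to 0.570 mM in summer, so the ledger told me that they could run, but not how far.
- The forecast stood on the same guess: “My guess is that the impurity poisons catalyst roughly one to one”. It gave dusk > dawn > summer > noon > winter at 20 h and dusk > dawn > noon > summer > winter at 6.0 d, with 95 % for the first flask and 1 % for the last, a number for winter where my ledger gave none.
- The flasks gave dusk > dawn > noon > summer > winter at 20 h and dusk > dawn > noon > summer > winter at 6.0 d, with dusk first at 48.6 % and winter last at 0.0363 %, still 0.0363 % at 6.0 d.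

    partner + free catalyst ⇌ catalyst intermediate A (K = 28.0 L mol⁻¹, k = 14.0 L mol⁻¹ min⁻¹, Ea = 46.0 kJ mol⁻¹, ΔH = −62.0 kJ mol⁻¹)
    catalyst intermediate D → free catalyst + product (k = 0.510 min⁻¹, Ea = 79.0 kJ mol⁻¹)
    starting material + catalyst intermediate A ⇌ catalyst intermediate B (K = 7.50 L mol⁻¹, k = 270 L mol⁻¹ min⁻¹, Ea = 38.0 kJ mol⁻¹, ΔH = −57.0 kJ mol⁻¹)
    catalyst intermediate B → released group + catalyst intermediate C (k = 0.620 min⁻¹, Ea = 74.0 kJ mol⁻¹)
    free catalyst + impurity → spent catalyst (k = 1000 L mol⁻¹ min⁻¹, Ea = 37.0 kJ mol⁻¹)
    catalyst intermediate C ⇌ catalyst intermediate D (K = 2.30, k = 1.00 min⁻¹, Ea = 71.0 kJ mol⁻¹, ΔH = −66.0 kJ mol⁻¹)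
    (constants at 0 °C)

- At 20.0 h winter held 100 % of its catalyst as spent catalyst and 0 % as free catalyst.
- Its impurity stood at 13 % of the charge, against the 13.0 % that −0.0300 mM of working catalyst had given.
- A neighbour of winter charged with 0.800 mM of free catalyst had a working catalyst of 0.570 mM, with 28.7 % of its charge booked to the impurity; it held 28.8 % as spent catalyst and reached 30.1 % of product at 20.0 h.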